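**Retrosynthetic overview**

- Numbering used throughout: ring C1 (CH3 and the C7=C8 chlorovinyl group), C2H2, C3 (Br and C9H2Br), C4HCl, C5H2, C6HCl. The strategy rests on the C6 chloride, which sits on the ring carbon next to quaternary C1 and cis to C7. This is the pattern of (Z)-3-chloro-2-methylprop-2-enal and makes a neopentyl chlorination unnecessary.
- The cyclohexane ring, the only ring, is closed in one catalytic enantioselective [4+2] cycloaddition of that enal with 2-(triisopropylsilyloxy)buta-1,3-diene. It forms C1–C2 and C5–C6, sets C1 and C6, and leaves a C3=C4 silyl enol ether.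
- After the ring: C7=C8 by Wittig chloromethylenation; C9 on C3 by base-free Mannich methylenation of the silyl enol ether; C4–Cl by reagent-controlled ketone reduction and invertive allylic chlorination; C3–Br and C9–Br by bromine addition to C3=C9.
- The dienophile is made with defined geometry from prop-2-yn-1-ol (anti carbomagnesiation, chlorination, oxidation), the diene from but-3-en-2-one.

Key step: step 4

Assumption: the sense of induction of the (S)-diphenylprolinol-derived catalyst is assigned from the formyl C–H···O binding model for 2-substituted enals; if the adduct proved antipodal, the (R)-catalyst would be used with no other change.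

**Route**

Step 1
Reactants: 1 prop-2-yn-1-ol
Product: 3 (Z)-3-chloro-2-methylprop-2-en-1-ol, via alkenylmagnesium alkoxide 2 (not isolated)
Conditions: MeMgBr (3 equiv), CuI (10 mol%), THF, −10 °C → rt; then NCS, −40 → 0 °C; aq. NH4Cl
Reagents that add atoms: methylmagnesium bromide, C[Mg]Br; N-chlorosuccinimide, ClN1C(=O)CCC1=O
Why: Copper-catalysed anti carbomagnesiation of the magnesium propargyl alkoxide puts methyl on C2 and magnesium on C3 inside a five-membered chelate (Mg cis to CH2O), and electrophilic chlorination of the alkenyl–magnesium bond proceeds with retention, so the chloride should emerge cis to CH2OH (Z).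

Step 2
Reactants: 3 (Z)-3-chloro-2-methylprop-2-en-1-ol
Product: 4 (Z)-3-chloro-2-methylprop-2-enal
Conditions: activated MnO2 (excess), CH2Cl2, rt, dark; filtered through Celite and used as a CH2Cl2 solution
Reagents that add atoms: none
Why: Allylic oxidation with MnO2 is neutral and selective for the allylic alcohol, so the volatile β-chloro enal should be obtained without Z/E isomerisation and can go into the cycloaddition without isolation from solvent.

Step 3
Reactants: 5 but-3-en-2-one
Product: 6 2-(triisopropylsilyloxy)buta-1,3-diene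
Conditions: iPr3SiOTf, Et3N, Et2O, 0 °C → rt
Reagents that add atoms: triisopropylsilyl trifluoromethanesulfonate, CC(C)[Si](C(C)C)(C(C)C)OS(=O)(=O)C(F)(F)F
Why: Soft enolisation (O-silylation of the ketone by the silyl triflate, then deprotonation of the methyl group by the amine) gives the cross-conjugated 2-silyloxydiene.

Step 4
Reactants: 4 (Z)-3-chloro-2-methylprop-2-enal; 6 2-(triisopropylsilyloxy)buta-1,3-diene
Product: 7 (1S,6S)-6-chloro-1-methyl-4-[(triisopropylsilyl)oxy]cyclohex-3-ene-1-carbaldehyde
Conditions: (S)-3,3-diphenyl-1-(o-tolyl)tetrahydro-1H,3H-pyrrolo[1,2-c][1,3,2]oxazaborole (C24H24BNO, 20 mol%) protonated with HNTf2 (18 mol%), 6 (1.5 equiv), CH2Cl2, −78 → −20 °C; Et3N quench; Et3N-deactivated silica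
Reagents that add atoms: none
Why: The N-protonated oxazaborolidine binds the formyl oxygen of s-trans 4 (B–O coordination supported by a formyl C–H···O contact to the ring oxygen) and lowers its LUMO, so that 6 adds in a concerted but asynchronous [4+2] cycloaddition in which the enol-ether CH2 terminus bonds to the chlorine-bearing β-carbon (C5–C6) ahead of C2–C1. The closest known reaction type is the oxazaborolidinium-catalysed Diels–Alder reaction of 2-substituted acroleins with 2-silyloxybutadienes; the 3-chloro substituent on the enal is the untested variable and should slow the reaction. The six-membered carbocycle closes by intermolecular [4+2] cycloaddition, both ring bonds being made in one step, and there is no endo/exo question because the diene termini are unsubstituted. C1 is set by the catalyst, whose carbinol aryl group screens one face of the bound enal so that the diene reaches the α-carbon from the face on which CHO, C6 and CH3 run clockwise; C6 follows from C1 because addition is suprafacial and the Z geometry of 4 places Cl cis to CHO. The step needs para regioselectivity, which the 2-silyloxy group secures by making the CH2 next to C–O the nucleophilic diene terminus, and it needs ring closure to outrun loss of chloride from the β-position, which low temperature and a concerted pathway should favour.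

Step 5
Reactants: 7 (1S,6S)-6-chloro-1-methyl-4-[(triisopropylsilyl)oxy]cyclohex-3-ene-1-carbaldehyde
Product: 8 {[(4S,5S)-5-chloro-4-[(Z)-2-chloroethenyl]-4-methylcyclohex-1-en-1-yl]oxy}triisopropylsilane
Conditions: Ph3P(CH2Cl)Cl, NaHMDS, THF, −78 °C; then 7, −78 → 0 °C
Reagents that add atoms: (chloromethyl)triphenylphosphonium chloride, ClC[P+](c1ccccc1)(c1ccccc1)c1ccccc1.[Cl-]
Why: Wittig chloromethylenation with the unstabilised ylide under lithium-free conditions should favour the cis oxaphosphetane and hence the Z chloroalkene with this hindered, non-enolisable aldehyde (any E isomer to be removed by chromatography), while the silyl enol ether and both stereocentres are untouched.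

Step 6
Reactants: 8 {[(4S,5S)-5-chloro-4-[(Z)-2-chloroethenyl]-4-methylcyclohex-1-en-1-yl]oxy}triisopropylsilane
Product: 11 (4S,5S)-5-chloro-4-[(Z)-2-chloroethenyl]-4-methyl-2-methylidenecyclohexan-1-one, via Mannich base 9 (not isolated), via trimethylammonium iodide 10 (not isolated)
Conditions: Me2N=CH2+ I− (Eschenmoser's salt), CH2Cl2, rt; cold aq. NaHCO3 wash; MeI, CH2Cl2, rt; aq. NaHCO3/CH2Cl2, rt; crude enone used at once
Reagents that add atoms: N,N-dimethylmethyleneiminium iodide, C=[N+](C)C.[I-]
Why: The Mukaiyama–Mannich reaction of the regiodefined silyl enol ether with the preformed iminium salt places C9 on C3 without base, and quaternisation followed by bicarbonate-induced E1cB loss of trimethylamine (the classical Mannich-base route to α-methylene ketones) should be much faster than loss of the chloride at C6, which needs a stronger base.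

Step 7
Reactants: 11 (4S,5S)-5-chloro-4-[(Z)-2-chloroethenyl]-4-methyl-2-methylidenecyclohexan-1-one
Product: 12 (1S,4S,5S)-5-chloro-4-[(Z)-2-chloroethenyl]-4-methyl-2-methylidenecyclohexan-1-ol
Conditions: (R)-1-methyl-3,3-diphenyltetrahydro-1H,3H-pyrrolo[1,2-c][1,3,2]oxazaborole ((R)-Me-CBS, C18H20BNO, 0.5 equiv), catecholborane, toluene, −78 °C; MeOH quench
Reagents that add atoms: none
Why: In this Corey–Bakshi–Shibata reduction the (R)-oxazaborolidine should bind the ketone with the sp2-substituted C3 as the large group and deliver hydride to the face cis to the C6 chloride (an equatorial trajectory on the conformer with equatorial chlorine), setting the C4 carbinol centre S, hydroxyl trans to the C6 chloride, by catalyst control with 1,2-selectivity at low temperature.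

Step 8
Reactants: 12 (1S,4S,5S)-5-chloro-4-[(Z)-2-chloroethenyl]-4-methyl-2-methylidenecyclohexan-1-ol
Product: 13 (1S,2S,4R)-2,4-dichloro-1-[(Z)-2-chloroethenyl]-1-methyl-5-methylidenecyclohexane
Conditions: PPh3, Cl3CC(O)CCl3, CH2Cl2, −20 → 0 °C
Reagents that add atoms: hexachloroacetone, ClC(Cl)(Cl)C(=O)C(Cl)(Cl)Cl
Why: Appel-type deoxychlorination with PPh3/hexachloroacetone converts secondary allylic alcohols to chlorides by SN2 displacement of the oxyphosphonium group with inversion and little allylic transposition, so the axial C4 oxygen should be replaced by an equatorial chlorine cis to the C6 chloride.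

Step 9
Reactants: 13 (1S,2S,4R)-2,4-dichloro-1-[(Z)-2-chloroethenyl]-1-methyl-5-methylidenecyclohexane
Product: 14 (1S,2R,4S,5S)-1-bromo-1-(bromomethyl)-2,4-dichloro-5-[(Z)-2-chloroethenyl]-5-methylcyclohexane
Conditions: Br2 (1.0 equiv), CH2Cl2, −78 °C, dark
Reagents that add atoms: bromine, BrBr
Why: Electrophilic anti addition of bromine to the 1,1-disubstituted alkene (the chlorovinyl group is deactivated) should proceed through a bromonium ion on the face away from the axial chlorovinyl group, opened by bromide at tertiary C3 from the opposite side, which gives the axial C3 bromide cis to C4–Cl and the equatorial CH2Br, the epimer that avoids a 1,3-diaxial CH2Br/chlorovinyl interaction.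

**Compound list**

1 | prop-2-yn-1-ol | OCC#C | starting material
2 | bromomagnesium (Z)-3-(bromomagnesio)-2-methylprop-2-en-1-olate (chelated alkenylmagnesium alkoxide) | Br[Mg]/C=C(/C)CO[Mg]Br | intermediate
3 | (Z)-3-chloro-2-methylprop-2-en-1-ol | Cl/C=C(/C)CO | intermediate
4 | (Z)-3-chloro-2-methylprop-2-enal | Cl/C=C(/C)C=O | intermediate
5 | but-3-en-2-one | CC(=O)C=C | starting material
6 | 2-(triisopropylsilyloxy)buta-1,3-diene | C=CC(=C)O[Si](C(C)C)(C(C)C)C(C)C | intermediate
7 | (1S,6S)-6-chloro-1-methyl-4-[(triisopropylsilyl)oxy]cyclohex-3-ene-1-carbaldehyde (Cl cis to CHO) | C[C@@]1(C=O)CC=C(O[Si](C(C)C)(C(C)C)C(C)C)C[C@@H]1Cl | intermediate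
8 | {[(4S,5S)-5-chloro-4-[(Z)-2-chloroethenyl]-4-methylcyclohex-1-en-1-yl]oxy}triisopropylsilane | C[C@@]1(/C=C\Cl)CC=C(O[Si](C(C)C)(C(C)C)C(C)C)C[C@@H]1Cl | intermediate
9 | (4S,5S)-5-chloro-4-[(Z)-2-chloroethenyl]-2-[(dimethylamino)methyl]-4-methylcyclohexan-1-one (both C2 epimers) | C[C@@]1(/C=C\Cl)CC(CN(C)C)C(=O)C[C@@H]1Cl | intermediate
10 | 1-[(4S,5S)-4-chloro-5-[(Z)-2-chloroethenyl]-5-methyl-2-oxocyclohexyl]-N,N,N-trimethylmethanaminium iodide | C[C@@]1(/C=C\Cl)CC(C[N+](C)(C)C)C(=O)C[C@@H]1Cl.[I-] | intermediate
11 | (4S,5S)-5-chloro-4-[(Z)-2-chloroethenyl]-4-methyl-2-methylidenecyclohexan-1-one | C[C@@]1(/C=C\Cl)CC(=C)C(=O)C[C@@H]1Cl | intermediate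
12 | (1S,4S,5S)-5-chloro-4-[(Z)-2-chloroethenyl]-4-methyl-2-methylidenecyclohexan-1-ol (OH trans to the ring chloride) | C[C@@]1(/C=C\Cl)CC(=C)[C@@H](O)C[C@@H]1Cl | intermediate
13 | (1S,2S,4R)-2,4-dichloro-1-[(Z)-2-chloroethenyl]-1-methyl-5-methylidenecyclohexane | C[C@@]1(/C=C\Cl)CC(=C)[C@H](Cl)C[C@@H]1Cl | intermediate
14 | (1S,2R,4S,5S)-1-bromo-1-(bromomethyl)-2,4-dichloro-5-[(Z)-2-chloroethenyl]-5-methylcyclohexane | C[C@@]1(/C=C\Cl)C[C@@](Br)(CBr)[C@H](Cl)C[C@@H]1Cl | target

**Step count**

Total: 9 steps. Longest linear sequence: 8 steps (steps 1, 2, 4, 5, 6, 7, 8, 9 from prop-2-yn-1-ol).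

**Steps most likely to fail**

Step 4. The trisubstituted, chlorine-bearing dienophile may add too slowly. The activated enal may instead take a stepwise Mukaiyama–Michael course and expel chloride from the β-carbon before the ring closes. The bound enal may also lose its Z geometry, or face selection may erode. Fallback, setting out from 4 and 6 and coming back at 12: the two are heated without any acid (toluene, BHT, sealed tube, about 110 °C), where a more synchronous thermal [4+2] cycloaddition is expected. This gives 7 as a racemate, that is together with (1R,6R)-6-chloro-1-methyl-4-[(triisopropylsilyl)oxy]cyclohex-3-ene-1-carbaldehyde F1. The racemate is taken through steps 5 and 6 unchanged, which gives in addition {[(4R,5R)-5-chloro-4-[(Z)-2-chloroethenyl]-4-methylcyclohex-1-en-1-yl]oxy}triisopropylsilane F2, the unisolated (4R,5R)-5-chloro-4-[(Z)-2-chloroethenyl]-2-[(dimethylamino)methyl]-4-methylcyclohexan-1-one F3 and its methiodide 1-[(4R,5R)-4-chloro-5-[(Z)-2-chloroethenyl]-5-methyl-2-oxocyclohexyl]-N,N,N-trimethylmethanaminium iodide F4, and (4R,5R)-5-chloro-4-[(Z)-2-chloroethenyl]-4-methyl-2-methylidenecyclohexan-1-one F5. The enantiomers are parted in step 7: under catalyst control the (R)-oxazaborolidine reduces both enones to S carbinols, so 11 gives 12 while F5 gives the diastereomeric (1S,4R,5R)-5-chloro-4-[(Z)-2-chloroethenyl]-4-methyl-2-methylidenecyclohexan-1-ol F6, which is removed by chromatography (divergent reaction of a racemate).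

Step 7. The intrinsic preference of the ring for hydride attack from the other face may compete with catalyst control and lower the facial selectivity, and the s-cis enone may undergo conjugate reduction. Fallback, setting out from 11 and coming back at 12: substrate-controlled Luche reduction (NaBH4, CeCl3·7H2O, MeOH, −78 °C) should give the epimeric (1R,4S,5S)-5-chloro-4-[(Z)-2-chloroethenyl]-4-methyl-2-methylidenecyclohexan-1-ol F7, with hydroxyl cis to the ring chloride. Both chair conformers lead to it: axial attack on the one with equatorial chlorine, and equatorial attack on the one whose axial chlorine blocks the axial path. Mitsunobu inversion with 4-nitrobenzoic acid (PPh3, DIAD, toluene, 0 °C) then gives (1S,4S,5S)-5-chloro-4-[(Z)-2-chloroethenyl]-4-methyl-2-methylidenecyclohexyl 4-nitrobenzoate F8, and methanolysis (K2CO3, MeOH, 0 °C) gives 12.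

Step 9. Bromide may open the bromonium ion at the CH2 terminus or bromine may add from the hindered face, which inverts the outcome at C3. Bromine may also attack the chlorovinyl group if the exocyclic alkene reacts slowly. Fallback, setting out from 13 and coming back at 14: if the kinetic addition gives mainly (1R,2R,4S,5S)-1-bromo-1-(bromomethyl)-2,4-dichloro-5-[(Z)-2-chloroethenyl]-5-methylcyclohexane F9, control is shifted from kinetic to thermodynamic. Vicinal dibromides interconvert through the bromonium–bromide ion pair (1,2-dibromide rearrangement). Warming isolated F9 with ZnBr2 in MeCN/CH2Cl2 should therefore move it to 14, the more stable epimer with equatorial CH2Br.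

**Further compounds**

F1 | step 4 | (1R,6R)-6-chloro-1-methyl-4-[(triisopropylsilyl)oxy]cyclohex-3-ene-1-carbaldehyde | C[C@]1(C=O)CC=C(O[Si](C(C)C)(C(C)C)C(C)C)C[C@H]1Cl
F2 | step 4 | {[(4R,5R)-5-chloro-4-[(Z)-2-chloroethenyl]-4-methylcyclohex-1-en-1-yl]oxy}triisopropylsilane | C[C@]1(/C=C\Cl)CC=C(O[Si](C(C)C)(C(C)C)C(C)C)C[C@H]1Cl
F3 | step 4 | (4R,5R)-5-chloro-4-[(Z)-2-chloroethenyl]-2-[(dimethylamino)methyl]-4-methylcyclohexan-1-one | C[C@]1(/C=C\Cl)CC(CN(C)C)C(=O)C[C@H]1Cl
F4 | step 4 | 1-[(4R,5R)-4-chloro-5-[(Z)-2-chloroethenyl]-5-methyl-2-oxocyclohexyl]-N,N,N-trimethylmethanaminium iodide | C[C@]1(/C=C\Cl)CC(C[N+](C)(C)C)C(=O)C[C@H]1Cl.[I-]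
F5 | step 4 | (4R,5R)-5-chloro-4-[(Z)-2-chloroethenyl]-4-methyl-2-methylidenecyclohexan-1-one | C[C@]1(/C=C\Cl)CC(=C)C(=O)C[C@H]1Cl
F6 | step 4 | (1S,4R,5R)-5-chloro-4-[(Z)-2-chloroethenyl]-4-methyl-2-methylidenecyclohexan-1-ol | C[C@]1(/C=C\Cl)CC(=C)[C@@H](O)C[C@H]1Cl
F7 | step 7 | (1R,4S,5S)-5-chloro-4-[(Z)-2-chloroethenyl]-4-methyl-2-methylidenecyclohexan-1-ol | C[C@@]1(/C=C\Cl)CC(=C)[C@H](O)C[C@@H]1Cl
F8 | step 7 | (1S,4S,5S)-5-chloro-4-[(Z)-2-chloroethenyl]-4-methyl-2-methylidenecyclohexyl 4-nitrobenzoate | C[C@@]1(/C=C\Cl)CC(=C)[C@@H](OC(=O)c2ccc(cc2)[N+](=O)[O-])C[C@@H]1Cl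
F9 | step 9 | (1R,2R,4S,5S)-1-bromo-1-(bromomethyl)-2,4-dichloro-5-[(Z)-2-chloroethenyl]-5-methylcyclohexane | C[C@@]1(/C=C\Cl)C[C@](Br)(CBr)[C@H](Cl)C[C@@H]1Cl
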